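**Strategy.** Confluentic acid is cut at the depside ester into a ring B phenol and a ring A acid whose 2-oxoheptyl ketone is masked as a dioxolane. Everything rests on ring A's contiguous array of C2 oxygen, C1 carboxyl carbon and C6 CH2–carbonyl arm: 3,5-dimethoxybenzyne, released from silyl triflate 8, inserts into a C–C bond of dimethyl malonate 9, forming the C1–carboxyl and C6–CH2 bonds of homophthalate 11 in one operation. Precursor 8 carries trimethylsilyl between triflate and methoxy, so the flanking methoxy steers the regiochemistry. Chelation-controlled demethylation, Weinreb ketone synthesis, ketalisation, saponification, carbodiimide coupling and two deprotections finish the route.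

Key step: step 4

Assumption: olivetolic acid 18 and pentylmagnesium bromide 14 are taken as purchasable; the target has no stereocentre, so no step has to set configuration. Ring A is numbered from the carboxyl-bearing carbon (C1), with C2–OH, C4–OMe and the side arm on C6.

Step 1
Reactants: 1 3,5-dimethoxyphenol
Product: 2 3,5-dimethoxyphenyl N-isopropylcarbamate
Conditions: i-PrNCO, Et3N (cat.), CH2Cl2, 23 °C
Reagents that add atoms: isopropyl isocyanate, CC(C)N=C=O
Why: Amine-catalysed addition of the phenol O–H across the isocyanate (carbamoylation) should be clean and installs an N-monoalkyl carbamate that directs metalation strongly yet can be removed later under mild base.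

Step 2
Reactants: 2 3,5-dimethoxyphenyl N-isopropylcarbamate
Product: 6 3,5-dimethoxy-2-(trimethylsilyl)phenyl N-isopropylcarbamate, via N-TBS carbamate 3 (not isolated), via ortho-lithiated N-TBS carbamate 4 (not isolated), via C-silylated N-TBS carbamate 5 (not isolated)
Conditions: TBSOTf, TMEDA, Et2O, 0 → 23 °C; n-BuLi, TMEDA, −78 °C; TMSCl, −78 → 23 °C; aq. NaHSO4
Reagents that add atoms: chlorotrimethylsilane, C[Si](C)(C)Cl; tert-butyldimethylsilyl trifluoromethanesulfonate, CC(C)(C)[Si](C)(C)OS(=O)(=O)C(F)(F)F (silyl group held only in 3 to 5); n-butyllithium, [Li]CCCC (lithium held only in 4)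
Why: Directed ortho-metalation: once the N–H is blocked in the flask as the N-silyl carbamate, n-BuLi/TMEDA should remove the proton between the carbamate and a methoxy group (the two such positions are equivalent by symmetry and doubly activated, so the position between the two methoxy groups should not compete), TMSCl traps the aryllithium at −78 °C before an anionic Fries shift can set in, and the acidic work-up removes the N-silyl group.

Step 3
Reactants: 6 3,5-dimethoxy-2-(trimethylsilyl)phenyl N-isopropylcarbamate
Product: 8 3,5-dimethoxy-2-(trimethylsilyl)phenyl trifluoromethanesulfonate, via 3,5-dimethoxy-2-(trimethylsilyl)phenol 7 (not isolated)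
Conditions: DBU, Et2NH, MeCN, 40 °C; PhNTf2, 23 °C
Reagents that add atoms: N-phenylbis(trifluoromethanesulfonimide), O=S(=O)(N(c1ccccc1)S(=O)(=O)C(F)(F)F)C(F)(F)F
Why: DBU-induced E1cB loss of isopropyl isocyanate, captured by diethylamine as a urea, should free the hindered phenoxide, which PhNTf2 sulfonylates in the same pot (carbamate cleavage then O-triflation), so the ortho-silyl phenol is never handled.

Step 4
Reactants: 8 3,5-dimethoxy-2-(trimethylsilyl)phenyl trifluoromethanesulfonate; 9 dimethyl malonate
Product: 11 methyl 2,4-dimethoxy-6-(2-methoxy-2-oxoethyl)benzoate, via 3,5-dimethoxybenzyne 10 (not isolated)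
Conditions: KF, 18-crown-6, THF, 23 °C (9 in excess, 8 added slowly)
Reagents that add atoms: none
Why: Fluoride attacks silicon and triflate leaves to give aryne 10; the malonate carbanion then adds to the aryne carbon that becomes C6, the one remote from the flanking methoxy group, so that the aryl anion develops at C1 next to the inductively withdrawing C2 oxygen. That C1 anion adds to one ester carbonyl of the attached malonate unit to give a strained benzocyclobutene alkoxide, which fragments by retro-aldol-type C–C cleavage to the ester-stabilised benzylic carbanion and is protonated by malonate, leaving CO2Me on C1 and CH2CO2Me on C6. The closest known reaction type is the fluoride-induced insertion of arynes into the C–C σ bond of malonates and β-keto esters (aryne acyl-alkylation). No ring remains closed, since the four-membered ring formed by 4-exo-trig attack of the aryl anion is opened again in the same cascade, and no stereocentre is created. The step needs regioselective addition to the unsymmetrical aryne, which the methoxy group beside the triple bond should secure through its inductive effect and the distortion it imposes on the aryne; it also needs insertion to outrun simple α-arylation and a second arylation of 11, for which the excess of 9 and the slow release of the aryne are chosen.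

Step 5
Reactants: 11 methyl 2,4-dimethoxy-6-(2-methoxy-2-oxoethyl)benzoate
Product: 12 methyl 2-hydroxy-4-methoxy-6-(2-methoxy-2-oxoethyl)benzoate
Conditions: BCl3, CH2Cl2, −78 → 0 °C; H2O
Reagents that add atoms: none
Why: Chelation-controlled ether cleavage: BCl3 binds between the ring ester carbonyl and the ortho (C2) methoxy oxygen, so chloride should remove only that methyl group, leaving the C4 methyl ether and both methyl esters untouched at low temperature, and no ketone is yet present that could lactonise under the Lewis acid.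

Step 6
Reactants: 12 methyl 2-hydroxy-4-methoxy-6-(2-methoxy-2-oxoethyl)benzoate
Product: 13 methyl 2-hydroxy-4-methoxy-6-{2-[methoxy(methyl)amino]-2-oxoethyl}benzoate
Conditions: MeNH(OMe)·HCl, i-PrMgCl, THF, −20 → 0 °C; aq. NH4Cl
Reagents that add atoms: N,O-dimethylhydroxylamine hydrochloride, CNOC.Cl
Why: Weinreb amide synthesis from an ester: the chloromagnesium amide of N,O-dimethylhydroxylamine should aminolyse only the unhindered arylacetic ester, because the ring ester is flanked on both sides and further deactivated as its ortho magnesium phenoxide.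

Step 7
Reactants: 13 methyl 2-hydroxy-4-methoxy-6-{2-[methoxy(methyl)amino]-2-oxoethyl}benzoate; 14 pentylmagnesium bromide
Product: 15 methyl 2-hydroxy-4-methoxy-6-(2-oxoheptyl)benzoate
Conditions: n-C5H11MgBr (3 equiv), THF, −20 → 0 °C; aq. NH4Cl
Reagents that add atoms: none
Why: Weinreb ketone synthesis: after one equivalent of the Grignard reagent is spent on the phenol, a second adds to the amide to give a stable magnesium chelate that releases the ketone only on quenching, so over-addition is excluded and the shielded ring ester should not be attacked.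

Step 8
Reactants: 15 methyl 2-hydroxy-4-methoxy-6-(2-oxoheptyl)benzoate
Product: 16 methyl 2-hydroxy-4-methoxy-6-[(2-pentyl-1,3-dioxolan-2-yl)methyl]benzoate
Conditions: HOCH2CH2OH, HC(OMe)3, TsOH·H2O (cat.), CH2Cl2, 23 °C
Reagents that add atoms: ethylene glycol, OCCO
Why: Acid-catalysed ketalisation (dioxolane formation) driven by the orthoformate as water scavenger should proceed at room temperature, conditions mild enough that enol lactonisation onto the hydrogen-bonded, doubly flanked methyl ester (which would give the isocoumarin) should not compete.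

Step 9
Reactants: 16 methyl 2-hydroxy-4-methoxy-6-[(2-pentyl-1,3-dioxolan-2-yl)methyl]benzoate
Product: 17 2-hydroxy-4-methoxy-6-[(2-pentyl-1,3-dioxolan-2-yl)methyl]benzoic acid
Conditions: KOH, DMSO–H2O, 80 °C; 1 M HCl to pH 4, 0 °C
Reagents that add atoms: potassium hydroxide, [K+].[OH-]
Why: Saponification (hydroxide-mediated acyl–oxygen cleavage) of the hindered salicylate needs hot hydroxide in aqueous DMSO, which the dioxolane tolerates, and cold acidification only to pH 4 should keep the ketal and avoid decarboxylation of the electron-rich acid, which is used at once.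

Step 10
Reactants: 18 olivetolic acid (2,4-dihydroxy-6-pentylbenzoic acid)
Product: 19 benzyl 2,4-dihydroxy-6-pentylbenzoate
Conditions: BnBr, KHCO3, DMF, 23 °C
Reagents that add atoms: benzyl bromide, BrCc1ccccc1
Why: Carboxylate O-alkylation (SN2) under bicarbonate should esterify only the acid, since KHCO3 does not ionise the phenols and no acyl activation of the hindered, decarboxylation-prone acid is needed.

Step 11
Reactants: 19 benzyl 2,4-dihydroxy-6-pentylbenzoate
Product: 20 benzyl 2-hydroxy-4-(methoxymethoxy)-6-pentylbenzoate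
Conditions: MOMCl (1.05 equiv), i-Pr2NEt, CH2Cl2, 0 °C
Reagents that add atoms: chloromethyl methyl ether, COCCl
Why: Selective O-alkylation (MOM ether formation): the C4 hydroxyl is the only unchelated and more acidic phenol, whereas the C2 hydroxyl is held in a hydrogen bond to the ester carbonyl and should stay free with one equivalent of reagent.

Step 12
Reactants: 20 benzyl 2-hydroxy-4-(methoxymethoxy)-6-pentylbenzoate
Product: 21 benzyl 2-methoxy-4-(methoxymethoxy)-6-pentylbenzoate
Conditions: MeI, K2CO3, DMF, 40 °C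
Reagents that add atoms: iodomethane, CI
Why: Williamson ether synthesis under more forcing conditions should methylate the remaining chelated C2 phenol, and the MOM ether and the benzyl ester are stable to carbonate.

Step 13
Reactants: 21 benzyl 2-methoxy-4-(methoxymethoxy)-6-pentylbenzoate
Product: 22 benzyl 4-hydroxy-2-methoxy-6-pentylbenzoate
Conditions: HCl, MeOH, 40 °C
Reagents that add atoms: none
Why: Acid-catalysed acetal exchange (MOM removal) in methanol should free the C4 phenol, while the aryl methyl ether and the doubly ortho-substituted benzyl ester do not react under these conditions.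

Step 14
Reactants: 17 2-hydroxy-4-methoxy-6-[(2-pentyl-1,3-dioxolan-2-yl)methyl]benzoic acid; 22 benzyl 4-hydroxy-2-methoxy-6-pentylbenzoate
Product: 23 benzyl 4-({2-hydroxy-4-methoxy-6-[(2-pentyl-1,3-dioxolan-2-yl)methyl]benzoyl}oxy)-2-methoxy-6-pentylbenzoate
Conditions: DCC, DMAP (cat.), CH2Cl2, 0 → 23 °C
Reagents that add atoms: none
Why: Steglich esterification: the O-acylisourea of 17 is passed through the acylpyridinium to the only free, unchelated phenol of 22, the acid's own C2 hydroxyl being hydrogen-bonded and hindered, while the neutral conditions keep the dioxolane that prevents enol lactonisation of the activated acid.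

Step 15
Reactants: 23 benzyl 4-({2-hydroxy-4-methoxy-6-[(2-pentyl-1,3-dioxolan-2-yl)methyl]benzoyl}oxy)-2-methoxy-6-pentylbenzoate
Product: 24 benzyl 4-{[2-hydroxy-4-methoxy-6-(2-oxoheptyl)benzoyl]oxy}-2-methoxy-6-pentylbenzoate
Conditions: 1 M HCl, THF, 23 °C
Reagents that add atoms: water, O
Why: Acid-catalysed ketal hydrolysis in dilute aqueous acid at room temperature should unmask the ketone, the depside ester (stabilised by the hydrogen bond from the ortho hydroxyl) and the hindered benzyl ester being inert under these conditions.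

Step 16
Reactants: 24 benzyl 4-{[2-hydroxy-4-methoxy-6-(2-oxoheptyl)benzoyl]oxy}-2-methoxy-6-pentylbenzoate
Product: 25 confluentic acid
Conditions: H2 (1 atm), Pd/C, EtOAc, 23 °C
Reagents that add atoms: none
Why: Hydrogenolysis of the benzyl ester over palladium on carbon under neutral conditions should release the acid, with the aliphatic ketone, the depside ester and the aryl ethers untouched.

**Compound list**

1 | 3,5-dimethoxyphenol | COc1cc(O)cc(OC)c1 | starting material
2 | 3,5-dimethoxyphenyl N-isopropylcarbamate | COc1cc(OC)cc(OC(=O)NC(C)C)c1 | intermediate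
3 | 3,5-dimethoxyphenyl N-(tert-butyldimethylsilyl)-N-isopropylcarbamate | COc1cc(OC)cc(OC(=O)N(C(C)C)[Si](C)(C)C(C)(C)C)c1 | intermediate
4 | 2-lithio-3,5-dimethoxyphenyl N-(tert-butyldimethylsilyl)-N-isopropylcarbamate | [Li]c1c(OC)cc(OC)cc1OC(=O)N(C(C)C)[Si](C)(C)C(C)(C)C | intermediate
5 | 3,5-dimethoxy-2-(trimethylsilyl)phenyl N-(tert-butyldimethylsilyl)-N-isopropylcarbamate | COc1cc(OC)c([Si](C)(C)C)c(OC(=O)N(C(C)C)[Si](C)(C)C(C)(C)C)c1 | intermediate
6 | 3,5-dimethoxy-2-(trimethylsilyl)phenyl N-isopropylcarbamate | COc1cc(OC)c([Si](C)(C)C)c(OC(=O)NC(C)C)c1 | intermediate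
7 | 3,5-dimethoxy-2-(trimethylsilyl)phenol | COc1cc(OC)c([Si](C)(C)C)c(O)c1 | intermediate
8 | 3,5-dimethoxy-2-(trimethylsilyl)phenyl trifluoromethanesulfonate | COc1cc(OC)c([Si](C)(C)C)c(OS(=O)(=O)C(F)(F)F)c1 | intermediate
9 | dimethyl malonate | COC(=O)CC(=O)OC | starting material
10 | 3,5-dimethoxybenzyne (1,2-didehydro-3,5-dimethoxybenzene) | COC1=CC(OC)=CC#C1 | intermediate
11 | methyl 2,4-dimethoxy-6-(2-methoxy-2-oxoethyl)benzoate | COC(=O)Cc1cc(OC)cc(OC)c1C(=O)OC | intermediate
12 | methyl 2-hydroxy-4-methoxy-6-(2-methoxy-2-oxoethyl)benzoate | COC(=O)Cc1cc(OC)cc(O)c1C(=O)OC | intermediate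
13 | methyl 2-hydroxy-4-methoxy-6-{2-[methoxy(methyl)amino]-2-oxoethyl}benzoate | CON(C)C(=O)Cc1cc(OC)cc(O)c1C(=O)OC | intermediate
14 | pentylmagnesium bromide | CCCCC[Mg]Br | starting material
15 | methyl 2-hydroxy-4-methoxy-6-(2-oxoheptyl)benzoate | CCCCCC(=O)Cc1cc(OC)cc(O)c1C(=O)OC | intermediate
16 | methyl 2-hydroxy-4-methoxy-6-[(2-pentyl-1,3-dioxolan-2-yl)methyl]benzoate | CCCCCC1(Cc2cc(OC)cc(O)c2C(=O)OC)OCCO1 | intermediate
17 | 2-hydroxy-4-methoxy-6-[(2-pentyl-1,3-dioxolan-2-yl)methyl]benzoic acid | CCCCCC1(Cc2cc(OC)cc(O)c2C(=O)O)OCCO1 | intermediate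
18 | olivetolic acid (2,4-dihydroxy-6-pentylbenzoic acid) | CCCCCc1cc(O)cc(O)c1C(=O)O | starting material
19 | benzyl 2,4-dihydroxy-6-pentylbenzoate | CCCCCc1cc(O)cc(O)c1C(=O)OCc1ccccc1 | intermediate
20 | benzyl 2-hydroxy-4-(methoxymethoxy)-6-pentylbenzoate | CCCCCc1cc(OCOC)cc(O)c1C(=O)OCc1ccccc1 | intermediate
21 | benzyl 2-methoxy-4-(methoxymethoxy)-6-pentylbenzoate | CCCCCc1cc(OCOC)cc(OC)c1C(=O)OCc1ccccc1 | intermediate
22 | benzyl 4-hydroxy-2-methoxy-6-pentylbenzoate | CCCCCc1cc(O)cc(OC)c1C(=O)OCc1ccccc1 | intermediate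
23 | benzyl 4-({2-hydroxy-4-methoxy-6-[(2-pentyl-1,3-dioxolan-2-yl)methyl]benzoyl}oxy)-2-methoxy-6-pentylbenzoate | CCCCCC1(Cc2cc(OC)cc(O)c2C(=O)Oc2cc(CCCCC)c(C(=O)OCc3ccccc3)c(OC)c2)OCCO1 | intermediate
24 | benzyl 4-{[2-hydroxy-4-methoxy-6-(2-oxoheptyl)benzoyl]oxy}-2-methoxy-6-pentylbenzoate | CCCCCC(=O)Cc1cc(OC)cc(O)c1C(=O)Oc1cc(CCCCC)c(C(=O)OCc2ccccc2)c(OC)c1 | intermediate
25 | confluentic acid | CCCCCC(=O)Cc1cc(OC)cc(O)c1C(=O)Oc1cc(CCCCC)c(C(=O)O)c(OC)c1 | target

**Step count.** Total: 16 steps. Longest linear sequence: 12 steps (steps 1 to 9, then 14 to 16); the ring B branch is steps 10 to 13.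

**Steps most likely to fail**

Step 4 (aryne insertion). The malonate carbanion may arylate without the acyl shift, product 11 may be arylated a second time at its acidic CH2 group, or addition to the aryne may lose regiocontrol. The fallback replaces the aryne by a cross-coupling and sets out from carbamate 2. Lithiation as in step 2 (through 3 and 4) with a methyl chloroformate quench should give methyl 2-{[N-(tert-butyldimethylsilyl)-N-isopropylcarbamoyl]oxy}-4,6-dimethoxybenzoate F1. Acidic work-up should convert it to methyl 2,4-dimethoxy-6-[(isopropylcarbamoyl)oxy]benzoate F2. DBU/Et2NH then PhNTf2, as in step 3, should give methyl 2-hydroxy-4,6-dimethoxybenzoate F3 and from it methyl 2,4-dimethoxy-6-{[(trifluoromethyl)sulfonyl]oxy}benzoate F4. Palladium-catalysed α-arylation of dimethyl malonate 9 with F4 (Pd(OAc)2, XPhos, Cs2CO3, toluene, 90 °C) should give dimethyl 2-[3,5-dimethoxy-2-(methoxycarbonyl)phenyl]malonate F5. Krapcho demethoxycarbonylation (LiCl, wet DMSO, 140 °C) then comes back to the route at 11.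

Step 8 (ketalisation). Under acid the enol or hemiketal oxygen may attack the neighbouring ester and close the isocoumarin with loss of methanol faster than the dioxolane forms, or the ketal may be lost again at the acidification of step 9. The fallback uses a sulfur ketal that cannot revert under acid and sets out from keto ester 15. Ethane-1,2-dithiol with BF3·OEt2 in CH2Cl2 at 0 °C should give methyl 2-hydroxy-4-methoxy-6-[(2-pentyl-1,3-dithiolan-2-yl)methyl]benzoate F6. Saponification as in step 9 should give 2-hydroxy-4-methoxy-6-[(2-pentyl-1,3-dithiolan-2-yl)methyl]benzoic acid F7. Coupling with 22 as in step 14 should give benzyl 4-({2-hydroxy-4-methoxy-6-[(2-pentyl-1,3-dithiolan-2-yl)methyl]benzoyl}oxy)-2-methoxy-6-pentylbenzoate F8. Alkylative hydrolysis (MeI, CaCO3, MeCN–H2O, 45 °C) then comes back to the route at 24.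

Step 14 (depside coupling). Acyl transfer from the doubly ortho-substituted O-acylisourea to the phenol may be slow, so that rearrangement to the N-acylurea or self-acylation through the acid's own hydroxyl takes over. The fallback blocks that hydroxyl and uses an acid chloride, and it sets out from ketal ester 16. BnBr with K2CO3 in DMF at 60 °C should give methyl 2-(benzyloxy)-4-methoxy-6-[(2-pentyl-1,3-dioxolan-2-yl)methyl]benzoate F9. KOH in aqueous DMSO at 100 °C should give 2-(benzyloxy)-4-methoxy-6-[(2-pentyl-1,3-dioxolan-2-yl)methyl]benzoic acid F10. The neutral reagent 1-chloro-N,N,2-trimethylprop-1-en-1-amine in CH2Cl2 should give 2-(benzyloxy)-4-methoxy-6-[(2-pentyl-1,3-dioxolan-2-yl)methyl]benzoyl chloride F11. Acylation of 22 (Et3N, DMAP, CH2Cl2) should give benzyl 4-({2-(benzyloxy)-4-methoxy-6-[(2-pentyl-1,3-dioxolan-2-yl)methyl]benzoyl}oxy)-2-methoxy-6-pentylbenzoate F12. 1 M HCl in THF should give benzyl 4-{[2-(benzyloxy)-4-methoxy-6-(2-oxoheptyl)benzoyl]oxy}-2-methoxy-6-pentylbenzoate F13. Hydrogenolysis (H2, Pd/C, EtOAc) removes both benzyl groups and comes back to the route at target 25.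

**Further compounds**

F1 | step 4 | methyl 2-{[N-(tert-butyldimethylsilyl)-N-isopropylcarbamoyl]oxy}-4,6-dimethoxybenzoate | COC(=O)c1c(OC)cc(OC)cc1OC(=O)N(C(C)C)[Si](C)(C)C(C)(C)C
F2 | step 4 | methyl 2,4-dimethoxy-6-[(isopropylcarbamoyl)oxy]benzoate | COC(=O)c1c(OC)cc(OC)cc1OC(=O)NC(C)C
F3 | step 4 | methyl 2-hydroxy-4,6-dimethoxybenzoate | COC(=O)c1c(O)cc(OC)cc1OC
F4 | step 4 | methyl 2,4-dimethoxy-6-{[(trifluoromethyl)sulfonyl]oxy}benzoate | COC(=O)c1c(OC)cc(OC)cc1OS(=O)(=O)C(F)(F)F
F5 | step 4 | dimethyl 2-[3,5-dimethoxy-2-(methoxycarbonyl)phenyl]malonate | COC(=O)C(C(=O)OC)c1cc(OC)cc(OC)c1C(=O)OC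
F6 | step 8 | methyl 2-hydroxy-4-methoxy-6-[(2-pentyl-1,3-dithiolan-2-yl)methyl]benzoate | CCCCCC1(Cc2cc(OC)cc(O)c2C(=O)OC)SCCS1
F7 | step 8 | 2-hydroxy-4-methoxy-6-[(2-pentyl-1,3-dithiolan-2-yl)methyl]benzoic acid | CCCCCC1(Cc2cc(OC)cc(O)c2C(=O)O)SCCS1
F8 | step 8 | benzyl 4-({2-hydroxy-4-methoxy-6-[(2-pentyl-1,3-dithiolan-2-yl)methyl]benzoyl}oxy)-2-methoxy-6-pentylbenzoate | CCCCCC1(Cc2cc(OC)cc(O)c2C(=O)Oc2cc(CCCCC)c(C(=O)OCc3ccccc3)c(OC)c2)SCCS1
F9 | step 14 | methyl 2-(benzyloxy)-4-methoxy-6-[(2-pentyl-1,3-dioxolan-2-yl)methyl]benzoate | CCCCCC1(Cc2cc(OC)cc(OCc3ccccc3)c2C(=O)OC)OCCO1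
F10 | step 14 | 2-(benzyloxy)-4-methoxy-6-[(2-pentyl-1,3-dioxolan-2-yl)methyl]benzoic acid | CCCCCC1(Cc2cc(OC)cc(OCc3ccccc3)c2C(=O)O)OCCO1
F11 | step 14 | 2-(benzyloxy)-4-methoxy-6-[(2-pentyl-1,3-dioxolan-2-yl)methyl]benzoyl chloride | CCCCCC1(Cc2cc(OC)cc(OCc3ccccc3)c2C(Cl)=O)OCCO1
F12 | step 14 | benzyl 4-({2-(benzyloxy)-4-methoxy-6-[(2-pentyl-1,3-dioxolan-2-yl)methyl]benzoyl}oxy)-2-methoxy-6-pentylbenzoate | CCCCCC1(Cc2cc(OC)cc(OCc3ccccc3)c2C(=O)Oc2cc(CCCCC)c(C(=O)OCc3ccccc3)c(OC)c2)OCCO1
F13 | step 14 | benzyl 4-{[2-(benzyloxy)-4-methoxy-6-(2-oxoheptyl)benzoyl]oxy}-2-methoxy-6-pentylbenzoate | CCCCCC(=O)Cc1cc(OC)cc(OCc2ccccc2)c1C(=O)Oc1cc(CCCCC)c(C(=O)OCc2ccccc2)c(OC)c1
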